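**Retrosynthetic overview**

1. Ring B (the 2,5-dimethoxycyclohexa-2,5-dienone) is opened last, at the bond between the spiro carbon and its C(OMe)= neighbour; ring A (the pentasubstituted cyclohexane) then carries the open chain CH=C(OMe)–CO–CH=C(OMe)2.
2. Enabling feature: in ring B the spiro carbon is the γ-carbon of the α-methoxy enone C(spiro)–CH=C(OMe)–C=O, and the carbon it must bond to is the β-carbon of a vinylogous ester, i.e. an acid-level carbon. γ-Deprotonation of the open chain therefore gives a 3-oxidohexatriene whose two ends are exactly these atoms; 6π electrocyclization and loss of methoxide close ring B, set the spiro centre and deliver the final oxidation level in one operation.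
3. The chain comes from aldol condensation of the ring-A carbaldehyde with 1,4,4-trimethoxybut-3-en-2-one; the aldehyde comes from one-carbon homologation of the ring-A ketone.
4. Ring A: organocatalytic annulation of crotonaldehyde with a β-keto ester (first stereocentre), then α′-arylation, MeLi addition with oxidative 1,3-transposition, face-selective hydrogenation and a second α-arylation (remaining centres by substrate or thermodynamic control).
5. Ring order: ring A (step 1), ring B (step 11); both aryl rings are bought as 1-bromo-2,4,5-trimethoxybenzene.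

Key step: step 11

Assumption: tert-butyl 3-oxohexanoate and 1,1-dimethoxyethene are taken as catalogue compounds; both are otherwise one known step from bulk chemicals.

**Route**

Step 1
Reactants: 1 (E)-but-2-enal; 2 tert-butyl 3-oxohexanoate
Product: 5 (5S)-2-ethyl-5-methylcyclohex-2-en-1-one, via Michael adduct 3 (not isolated), via cyclic keto ester 4 (not isolated)
Conditions: (R)-2-{bis[3,5-bis(trifluoromethyl)phenyl](trimethylsilyloxy)methyl}pyrrolidine (10 mol %), PhCO2H (10 mol %), toluene, 23 °C; then p-TsOH·H2O (20 mol %), 80 °C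
Reagents that add atoms: none
Why: Iminium-activated asymmetric Michael addition of the β-keto ester to the enal (the diarylprolinol silyl ether shields one face of the iminium ion and should set the methyl-bearing centre as S), followed by acid-catalysed intramolecular aldol condensation and dealkylative decarboxylation, i.e. an organocatalytic Robinson-type annulation.

Step 2
Reactants: 5 (5S)-2-ethyl-5-methylcyclohex-2-en-1-one; 6 1-bromo-2,4,5-trimethoxybenzene
Product: 8 (5S,6S)-2-ethyl-5-methyl-6-(2,4,5-trimethoxyphenyl)cyclohex-2-en-1-one, via lithium dienolate 7 (not isolated)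
Conditions: LiN(SiMe3)2, THF, −78 °C; then 6, Pd2(dba)3 (2.5 mol %), P(t-Bu)3 (10 mol %), −78 → 23 °C
Reagents that add atoms: none
Why: Palladium-catalysed α-arylation of the preformed kinetic (cross-conjugated, α′) enolate, a known reaction type for cyclic enones and vinylogous esters; the new benzylic centre is epimerisable and should settle trans to the adjacent methyl group.

Step 3
Reactants: 8 (5S,6S)-2-ethyl-5-methyl-6-(2,4,5-trimethoxyphenyl)cyclohex-2-en-1-one
Product: 9 (1R,5S,6S)-2-ethyl-1,5-dimethyl-6-(2,4,5-trimethoxyphenyl)cyclohex-2-en-1-ol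
Conditions: MeLi, CeCl3, THF, −78 °C
Reagents that add atoms: methyllithium, [Li]C
Why: 1,2-Addition of the weakly basic organocerium reagent to the enone carbonyl (this suppresses enolisation at the acidic α-aryl position), expected from the face opposite the neighbouring aryl group; the carbinol configuration is erased in step 4.

Step 4
Reactants: 9 (1R,5S,6S)-2-ethyl-1,5-dimethyl-6-(2,4,5-trimethoxyphenyl)cyclohex-2-en-1-ol
Product: 10 (4R,5S)-2-ethyl-3,5-dimethyl-4-(2,4,5-trimethoxyphenyl)cyclohex-2-en-1-one
Conditions: pyridinium chlorochromate, 4 Å molecular sieves, CH2Cl2, 23 °C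
Reagents that add atoms: pyridinium chlorochromate, [O-][Cr](=O)(=O)Cl.c1cc[nH+]cc1
Why: Babler–Dauben oxidative 1,3-transposition of a tertiary allylic alcohol (chromate ester, [3,3] shift, oxidation) moves the oxygen to the former β-carbon and gives the tetrasubstituted enone without touching a stereocentre.

Step 5
Reactants: 10 (4R,5S)-2-ethyl-3,5-dimethyl-4-(2,4,5-trimethoxyphenyl)cyclohex-2-en-1-one
Product: 11 (2R,3R,4R,5S)-2-ethyl-3,5-dimethyl-4-(2,4,5-trimethoxyphenyl)cyclohexan-1-one
Conditions: H2 (20 bar), Pd/C, EtOAc, 23 °C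
Reagents that add atoms: none
Why: Heterogeneous syn-hydrogenation of the tetrasubstituted enone from the face opposite the pseudo-axial 4-aryl group should place the 3-methyl and 2-ethyl groups cis to the aryl group; the 2-position is epimerisable and this isomer (ethyl equatorial, methyl axial) is also the thermodynamic one.

Step 6
Reactants: 11 (2R,3R,4R,5S)-2-ethyl-3,5-dimethyl-4-(2,4,5-trimethoxyphenyl)cyclohexan-1-one; 6 1-bromo-2,4,5-trimethoxybenzene
Product: 12 (2R,3R,4S,5R,6R)-2-ethyl-3,5-dimethyl-4,6-bis(2,4,5-trimethoxyphenyl)cyclohexan-1-one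
Conditions: Pd(OAc)2 (3 mol %), XPhos (6 mol %), NaOt-Bu, toluene, 80 °C
Reagents that add atoms: none
Why: Palladium-catalysed ketone α-arylation, selective for the methylene over the ethyl-bearing methine; the new α-aryl centre equilibrates under the basic conditions to the equatorial position, trans to the 5-methyl group.

Step 7
Reactants: 12 (2R,3R,4S,5R,6R)-2-ethyl-3,5-dimethyl-4,6-bis(2,4,5-trimethoxyphenyl)cyclohexan-1-one
Product: 14 (1S,2R,3S,4S,5R,6S)-2-ethyl-3,5-dimethyl-4,6-bis(2,4,5-trimethoxyphenyl)cyclohexane-1-carbaldehyde, via enol ether 13 (not isolated)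
Conditions: (methoxymethyl)triphenylphosphonium chloride, KN(SiMe3)2, THF, 0 → 50 °C; then 2 M HCl, THF, 23 °C; then K2CO3 (cat.), MeOH
Reagents that add atoms: (methoxymethyl)triphenylphosphonium chloride, COC[P+](c1ccccc1)(c1ccccc1)c1ccccc1.[Cl-]; water, O
Why: Wittig methoxymethylenation and acid hydrolysis of the enol ether (one-carbon homologation); the formyl-bearing centre is epimerisable and is equilibrated to the equatorial aldehyde, and its configuration is in any case lost again in step 11.

Step 8
Reactants: 15 methoxyacetyl chloride; 16 1,1-dimethoxyethene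
Product: 17 1,4,4-trimethoxybut-3-en-2-one
Conditions: 16 (2.2 equiv), Et2O, 0 → 23 °C
Reagents that add atoms: none
Why: C-Acylation of a ketene acetal by an acid chloride (addition at the nucleophilic CH2 terminus, loss of HCl, which the second equivalent of ketene acetal takes up); no amine base is used, so methoxyketene should not form.

Step 9
Reactants: 14 (1S,2R,3S,4S,5R,6S)-2-ethyl-3,5-dimethyl-4,6-bis(2,4,5-trimethoxyphenyl)cyclohexane-1-carbaldehyde; 17 1,4,4-trimethoxybut-3-en-2-one
Product: 19 1-[2-ethyl-3,5-dimethyl-4,6-bis(2,4,5-trimethoxyphenyl)cyclohexyl]-1-hydroxy-2,5,5-trimethoxypent-4-en-3-one, via lithium enolate 18 (not isolated)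
Conditions: 17, LiN(SiMe3)2, THF, −78 °C; then 14, −78 °C
Reagents that add atoms: none
Why: Directed aldol addition of the preformed lithium enolate (the CH2OMe group is the only enolisable position of 17) to the aldehyde; the two new chain centres form as a mixture and are removed in step 10.

Step 10
Reactants: 19 1-[2-ethyl-3,5-dimethyl-4,6-bis(2,4,5-trimethoxyphenyl)cyclohexyl]-1-hydroxy-2,5,5-trimethoxypent-4-en-3-one
Product: 21 (1Z)-1-[2-ethyl-3,5-dimethyl-4,6-bis(2,4,5-trimethoxyphenyl)cyclohexyl]-2,5,5-trimethoxypenta-1,4-dien-3-one, via mesylate 20 (not isolated)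
Conditions: MsCl, Et3N, CH2Cl2, 0 °C; then DBU, 23 °C
Reagents that add atoms: none
Why: Mesylation and E1cB elimination complete the aldol condensation and should give mainly the Z α-methoxy enone; the alkene geometry is of no consequence because this bond becomes a single bond in the trienolate of step 11.

Step 11
Reactants: 21 (1Z)-1-[2-ethyl-3,5-dimethyl-4,6-bis(2,4,5-trimethoxyphenyl)cyclohexyl]-2,5,5-trimethoxypenta-1,4-dien-3-one
Product: 24 tatanan B, via lithium trienolate 22 (not isolated), via spirocyclic ketal enolate 23 (not isolated)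
Conditions: lithium 2,2,6,6-tetramethylpiperidide, THF, −78 → 23 °C
Reagents that add atoms: none
Why: Proposed new method: the amide base removes the only acidic sp3 hydrogen of 21, the γ-hydrogen on the ring-A carbon, giving the lithium 3-oxido-1,3,5-hexatriene 22, whose enolate double bond is held Z by lithium chelation between the oxido and the adjacent methoxy oxygen, so that the ring-A carbon and the ketene-acetal carbon are the two ends of an s-cis,Z,s-cis triene. Thermal disrotatory 6π electrocyclization joins these two ends and closes ring B (six-membered carbocycle, closure by electrocyclization, helped by the oxido donor and by release of the allylic strain of the exocyclic trienolate), and the resulting enolate 23, which carries two methoxy groups on its β-carbon, expels methoxide (E1cB) to give the vinylogous ester and hence 24 without any later redox or methylation step. The closest known reaction types are the anion-accelerated 6π electrocyclization of oxido-hexatrienes made from dienones or from cyclobutenones and alkenyllithiums, and the collapse of cycloadducts of 1,1-dimethoxy-3-oxy-dienes to 3-methoxycyclohexenones; closure onto a fully substituted ring carbon with a ketene-acetal terminus has not been shown. The spiro carbon is the only new stereocentre: ring A sits in the chair with the 3-methyl group axial, this methyl blocks the axial face of the exocyclic double bond, and the ketene-acetal carbon should therefore bond from the equatorial face, which places C(OMe)= equatorial and CH= axial as in tatanan B. The step needs γ-deprotonation instead of attack of the base on the ketene acetal (secured by a hindered amide and the absence of any α′-sp3 hydrogen), six-electron instead of Nazarov-type four-electron closure (secured by anionic, acid-free conditions), and the face selectivity just described (secured by the axial methyl group).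

**Compound list**

1 | (E)-but-2-enal (crotonaldehyde) | C/C=C/C=O | starting material
2 | tert-butyl 3-oxohexanoate | CCCC(=O)CC(=O)OC(C)(C)C | starting material
3 | tert-butyl (3S)-2-butanoyl-3-methyl-5-oxopentanoate (epimers at C-2) | CCCC(=O)C(C(=O)OC(C)(C)C)[C@@H](C)CC=O | intermediate
4 | tert-butyl (6S)-3-ethyl-6-methyl-2-oxocyclohex-3-ene-1-carboxylate (epimers at C-1) | O=C1C(C(=O)OC(C)(C)C)[C@@H](C)CC=C1CC | intermediate
5 | (5S)-2-ethyl-5-methylcyclohex-2-en-1-one | O=C1C[C@@H](C)CC=C1CC | intermediate
6 | 1-bromo-2,4,5-trimethoxybenzene | COc1cc(OC)c(OC)cc1Br | starting material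
7 | lithium (3S)-6-ethyl-3-methylcyclohexa-1,5-dien-1-olate | [Li+].[O-]C1=C[C@@H](C)CC=C1CC | intermediate
8 | (5S,6S)-2-ethyl-5-methyl-6-(2,4,5-trimethoxyphenyl)cyclohex-2-en-1-one (aryl trans to methyl) | O=C1[C@H](c2cc(OC)c(OC)cc2OC)[C@@H](C)CC=C1CC | intermediate
9 | (1R,5S,6S)-2-ethyl-1,5-dimethyl-6-(2,4,5-trimethoxyphenyl)cyclohex-2-en-1-ol (expected major carbinol epimer) | O[C@]1(C)[C@H](c2cc(OC)c(OC)cc2OC)[C@@H](C)CC=C1CC | intermediate
10 | (4R,5S)-2-ethyl-3,5-dimethyl-4-(2,4,5-trimethoxyphenyl)cyclohex-2-en-1-one | CCC1=C(C)[C@H](c2cc(OC)c(OC)cc2OC)[C@@H](C)CC1=O | intermediate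
11 | (2R,3R,4R,5S)-2-ethyl-3,5-dimethyl-4-(2,4,5-trimethoxyphenyl)cyclohexan-1-one (2-Et, 3-Me and 4-Ar cis; 5-Me trans to 4-Ar) | CC[C@@H]1[C@H](C)[C@H](c2cc(OC)c(OC)cc2OC)[C@@H](C)CC1=O | intermediate
12 | (2R,3R,4S,5R,6R)-2-ethyl-3,5-dimethyl-4,6-bis(2,4,5-trimethoxyphenyl)cyclohexan-1-one (all substituents equatorial except the axial 3-methyl) | CC[C@@H]1[C@H](C)[C@H](c2cc(OC)c(OC)cc2OC)[C@@H](C)[C@H](c2cc(OC)c(OC)cc2OC)C1=O | intermediate
13 | 2-ethyl-1-(methoxymethylidene)-3,5-dimethyl-4,6-bis(2,4,5-trimethoxyphenyl)cyclohexane, ring centres as in 12, E/Z mixture | CC[C@@H]1[C@H](C)[C@H](c2cc(OC)c(OC)cc2OC)[C@@H](C)[C@H](c2cc(OC)c(OC)cc2OC)C1=COC | intermediate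
14 | (1S,2R,3S,4S,5R,6S)-2-ethyl-3,5-dimethyl-4,6-bis(2,4,5-trimethoxyphenyl)cyclohexane-1-carbaldehyde (formyl equatorial) | CC[C@@H]1[C@H](C)[C@H](c2cc(OC)c(OC)cc2OC)[C@@H](C)[C@H](c2cc(OC)c(OC)cc2OC)[C@H]1C=O | intermediate
15 | methoxyacetyl chloride | COCC(=O)Cl | starting material
16 | 1,1-dimethoxyethene | C=C(OC)OC | starting material
17 | 1,4,4-trimethoxybut-3-en-2-one | COCC(=O)C=C(OC)OC | intermediate
18 | lithium 1,4,4-trimethoxybuta-1,3-dien-2-olate | [Li+].[O-]C(=COC)C=C(OC)OC | intermediate
19 | 1-[2-ethyl-3,5-dimethyl-4,6-bis(2,4,5-trimethoxyphenyl)cyclohexyl]-1-hydroxy-2,5,5-trimethoxypent-4-en-3-one, ring as in 14, epimers at chain C-1 and C-2 | CC[C@@H]1[C@H](C)[C@H](c2cc(OC)c(OC)cc2OC)[C@@H](C)[C@H](c2cc(OC)c(OC)cc2OC)[C@H]1C(O)C(OC)C(=O)C=C(OC)OC | intermediate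
20 | methanesulfonate of 19 | CC[C@@H]1[C@H](C)[C@H](c2cc(OC)c(OC)cc2OC)[C@@H](C)[C@H](c2cc(OC)c(OC)cc2OC)[C@H]1C(OS(C)(=O)=O)C(OC)C(=O)C=C(OC)OC | intermediate
21 | (1Z)-1-[2-ethyl-3,5-dimethyl-4,6-bis(2,4,5-trimethoxyphenyl)cyclohexyl]-2,5,5-trimethoxypenta-1,4-dien-3-one, ring as in 14 | CC[C@@H]1[C@H](C)[C@H](c2cc(OC)c(OC)cc2OC)[C@@H](C)[C@H](c2cc(OC)c(OC)cc2OC)[C@H]1/C=C(\OC)C(=O)C=C(OC)OC | intermediate
22 | lithium 1-[2-ethyl-3,5-dimethyl-4,6-bis(2,4,5-trimethoxyphenyl)cyclohexylidene]-2,5,5-trimethoxypenta-2,4-dien-3-olate (3-oxidohexatriene) | CC[C@@H]1[C@H](C)[C@H](c2cc(OC)c(OC)cc2OC)[C@@H](C)[C@H](c2cc(OC)c(OC)cc2OC)C1=CC(OC)=C([O-])C=C(OC)OC.[Li+] | intermediate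
23 | lithium 7-ethyl-1,1,4-trimethoxy-8,10-dimethyl-9,11-bis(2,4,5-trimethoxyphenyl)spiro[5.5]undeca-2,4-dien-3-olate, configured as 24 | CC[C@@H]1[C@H](C)[C@H](c2cc(OC)c(OC)cc2OC)[C@@H](C)[C@H](c2cc(OC)c(OC)cc2OC)[C@]12C=C(OC)C([O-])=CC2(OC)OC.[Li+] | intermediate
24 | tatanan B, (6S,7R,8S,9S,10R,11R)-7-ethyl-1,4-dimethoxy-8,10-dimethyl-9,11-bis(2,4,5-trimethoxyphenyl)spiro[5.5]undeca-1,4-dien-3-one | CC[C@@H]1[C@H](C)[C@H](c2cc(OC)c(OC)cc2OC)[C@@H](C)[C@H](c2cc(OC)c(OC)cc2OC)[C@]12C=C(OC)C(=O)C=C2OC | target

**Step count**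

Total: 11 steps. Longest linear sequence: 10 steps (steps 1–7 and 9–11); step 8 is a one-step side branch.

**Steps most likely to fail**

1. Step 11 (Proposed new method). What may go wrong: slow or incomplete γ-deprotonation at the hindered ring carbon, attack of the base on the ketene acetal, failure of the crowded triene to close, or closure from the wrong face (giving the spiro epimer). The fallback uses known chemistry and reverses the order of bond formation in ring B, as in a Robinson spiroannulation. It sets out from aldehyde 14 and ketone 17. The potassium enolate of 14 (KOt-Bu, THF/t-BuOH) should add through its α-carbon to the ketene-acetal carbon of 17 with loss of methoxide (Michael addition–elimination, approach again from the equatorial face), giving the quaternary aldehyde 1-[(1E)-1,4-dimethoxy-3-oxobut-1-en-1-yl]-2-ethyl-3,5-dimethyl-4,6-bis(2,4,5-trimethoxyphenyl)cyclohexane-1-carbaldehyde F1. Intramolecular aldol condensation of its CH2OMe ketone onto the formyl group (KOt-Bu or pyrrolidinium acetate) then closes ring B at the CH=C(OMe) bond and comes back to the route at 24.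

2. Step 5. What may go wrong: poor facial selectivity (the 3-methyl epimer, trans to the aryl group) or no reduction of the tetrasubstituted enone. The fallback replaces undirected by hydroxyl-directed hydrogenation and sets out from 10. Luche reduction (NaBH4, CeCl3·7H2O, MeOH) should give, by axial hydride attack, (1R,4R,5S)-2-ethyl-3,5-dimethyl-4-(2,4,5-trimethoxyphenyl)cyclohex-2-en-1-ol F2, with the hydroxyl cis to the 5-methyl group and on the face opposite the aryl group. Hydrogenation with [Ir(cod)(PCy3)(py)]PF6 and H2 in CH2Cl2 delivers hydrogen syn to the hydroxyl and should give (1R,2R,3R,4R,5S)-2-ethyl-3,5-dimethyl-4-(2,4,5-trimethoxyphenyl)cyclohexan-1-ol F3. Oxidation with the periodinane DMP comes back to the route at 11.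

3. Step 7. What may go wrong: enolisation of the α-aryl ketone by the basic ylide, or no addition to the carbonyl group flanked by two substituents. The fallback avoids a basic carbon nucleophile and sets out from 12. Methylenation with Zn, CH2Br2 and TiCl4 (THF/CH2Cl2) should give 2-ethyl-3,5-dimethyl-1-methylidene-4,6-bis(2,4,5-trimethoxyphenyl)cyclohexane F4. Hydroboration from the unhindered equatorial face (9-BBN, then H2O2/NaOH) should give [2-ethyl-3,5-dimethyl-4,6-bis(2,4,5-trimethoxyphenyl)cyclohexyl]methanol with the hydroxymethyl group axial F5. Oxidation with the periodinane DMP gives the axial aldehyde, the 1-epimer of 14, F6, and K2CO3 in MeOH epimerises it to come back to the route at 14.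

**Further compounds**

F1 | step 11 | 1-[(1E)-1,4-dimethoxy-3-oxobut-1-en-1-yl]-2-ethyl-3,5-dimethyl-4,6-bis(2,4,5-trimethoxyphenyl)cyclohexane-1-carbaldehyde (formyl axial, ring centres as in 14) | CC[C@@H]1[C@H](C)[C@H](c2cc(OC)c(OC)cc2OC)[C@@H](C)[C@H](c2cc(OC)c(OC)cc2OC)[C@@]1(C=O)/C(OC)=C\C(=O)COC
F2 | step 5 | (1R,4R,5S)-2-ethyl-3,5-dimethyl-4-(2,4,5-trimethoxyphenyl)cyclohex-2-en-1-ol | CCC1=C(C)[C@H](c2cc(OC)c(OC)cc2OC)[C@@H](C)C[C@H]1O
F3 | step 5 | (1R,2R,3R,4R,5S)-2-ethyl-3,5-dimethyl-4-(2,4,5-trimethoxyphenyl)cyclohexan-1-ol | CC[C@@H]1[C@H](C)[C@H](c2cc(OC)c(OC)cc2OC)[C@@H](C)C[C@H]1O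
F4 | step 7 | 2-ethyl-3,5-dimethyl-1-methylidene-4,6-bis(2,4,5-trimethoxyphenyl)cyclohexane, ring centres as in 12 | CC[C@@H]1[C@H](C)[C@H](c2cc(OC)c(OC)cc2OC)[C@@H](C)[C@H](c2cc(OC)c(OC)cc2OC)C1=C
F5 | step 7 | [2-ethyl-3,5-dimethyl-4,6-bis(2,4,5-trimethoxyphenyl)cyclohexyl]methanol, hydroxymethyl axial (cis to the 3-methyl group) | CC[C@@H]1[C@H](C)[C@H](c2cc(OC)c(OC)cc2OC)[C@@H](C)[C@H](c2cc(OC)c(OC)cc2OC)[C@@H]1CO
F6 | step 7 | 1-epimer of 14 (formyl axial) | CC[C@@H]1[C@H](C)[C@H](c2cc(OC)c(OC)cc2OC)[C@@H](C)[C@H](c2cc(OC)c(OC)cc2OC)[C@@H]1C=O
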